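## Analysis of the target

Psiadiarabicin is a flavone: benzene ring A is fused to a 4-pyranone ring (O1, C2, C3, C4, C4a, C8a), and benzene ring B sits on C2. It has no stereocentre, so nothing has to be set or relayed. Ring A carries 5-OH, 6-OMe and 7-OMe; ring B carries 2'-OMe, 3'-OH, 4'-OMe and 5'-OMe; C3, C8 and C6' are CH. The two hydroxyls differ in kind: the 5-OH is hydrogen-bonded to the C4 carbonyl and is a poor nucleophile, whereas the 3'-OH is an ordinary phenol flanked by two methoxyls and is easily oxidised. Both rings are electron-rich, the pyranone is opened by hard nucleophiles at C2, and strong acids risk demethylation or isomerisation of the 5,6,7-pattern. The difficulty is to tell two hydroxyls from five methoxyls and to close the pyranone on the correct side of ring A. Closure by condensation through a phenol at C8a normally leaves a methyl group on O5 that must be removed late from a molecule with six other ethers. The strategy rests on ring A: O5 and O6 sit on adjacent carbons (a catechol when O6 is free), and C8a is para to C6. When that catechol is oxidised to the ortho-quinone, C8a becomes the β-carbon of the C5 carbonyl (C5(=O)–C4a=C8a) and of the C4 ketone. O1–C8a can therefore be made by conjugate addition of the diketone enol oxygen to an oxidised ring A, starting from C8a–H.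

## Retrosynthetic reasoning

16 to 15. The last bond cut is the O–benzyl bond at C3'. This hydroxyl must stay masked through the oxidation and the methylation, because a free 2,6-dimethoxyphenol unit on ring B would be oxidised and methylated alongside ring A. A benzyl ether comes off by neutral hydrogenolysis, which leaves the methoxyls and the pyranone alone.

15 to 14. The O–CH3 bond at C6 is cut next. The forward methylation has to choose O6 over O5; the chelation of the 5-OH to the C4 carbonyl provides that choice, so O5 is never protected and never deprotected.

14 to 11 (through 12 and 13). The strategic cut is O1–C8a. Cutting here, and not at O1–C2, turns ring A into a simple 1,2-dihydroxy-3-methoxy-4-acyl benzene with C8a as CH, a pattern that can be bought. The forward step must oxidise the catechol of 11 to ortho-quinone 12 without touching ring B, deliver the enol oxygen to C8a, and let 13 re-aromatise to 14.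

11 to 8 and 9. The C2–C3 bond of the diketone is cut, which divides the molecule into two halves of similar size. Acetophenone 9 already holds all three ring A oxygens in their final places. The forward reaction is a C-acylation of the lithium polyanion of 9 by acid chloride 8, so the phenols need no protection.

8 to 7 to 6. The acid chloride comes from acid 7. The C5'–OMe bond of 7 is cut back to the C5'–Br bond of 6, because copper-catalysed methoxylation replaces a halogen at exactly the carbon where electrophilic substitution puts it.

6 to 5 to 4. Acid 6 comes from aldehyde 5 by chlorite oxidation. The oxidation is placed at the bromide stage, when the ring has only one free, poorly activated position left for stray chlorination. The C5'–Br bond is cut back to aldehyde 4: C5' is para to the 2'-methoxyl and ortho to the 4'-methoxyl, while C6' is ortho to the formyl group.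

4 to 2 to 1. The C1'–CHO bond is cut, leaving ether 2, whose two positions ortho to a methoxyl are equivalent by symmetry, so formylation has one productive site. Ether 2 is the benzyl ether of commercial phenol 1, whose hydroxyl is already flanked by the two methoxyls that become 2'-OMe and 4'-OMe.

## Alternatives that were turned down

Alternative 1: Ring B is built rather than bought. Racemic 4-chloro-2,3-dimethoxycyclobut-2-en-1-one (A1) and methyl (Z)-3-methoxy-2-(tributylstannyl)prop-2-enoate (A2) are joined at C6'–C1' by a Stille coupling (Pd2(dba)3, tri(2-furyl)phosphine). On heating, the coupled cyclobutenone opens and recloses at C3'–C2' to give methyl 3-hydroxy-2,4,5-trimethoxybenzoate (A3), the former carbonyl carbon ending as C3' with its free hydroxyl.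
- For: the substitution pattern of ring B is written by the components, the only free hydroxyl is the one the target needs, and no directing effect has to be trusted. On regiochemical certainty for ring B this is stronger than the chosen route, which relies on formylation and bromination going where expected.
- Against: it spends its invention on the easy half. Acid 7 is reached from 1 in five ordinary steps, while A1 and A2 each need their own preparation and a stoichiometric tin reagent. A3 must still be protected, hydrolysed and joined to ring A, and the pyranone closure with the free 5-OH remains unsolved.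
- Comparison: the chosen strategy offers a shorter sequence and puts the new chemistry at O1–C8a, where the target is hard.

Alternative 2: The C2–C1' bond is cut. In 2-(benzyloxy)-6-bromo-3,4-dimethoxyphenyl 5,6,7-trimethoxy-4-oxo-4H-chromene-3-carboxylate (A4), zerovalent palladium formed from Pd(OAc)2 and PCy3·HBF4 inserts into C1'–Br and arylates C2–H. This forms C2–C1' and a six-membered lactone, giving the lactone-bridged 2-arylchromone (A5).
- For: the route is convergent, the ester tether fixes both the site on the chromone and the ortho relationship on ring B, and C2–H of a chromone is well suited to metalation–deprotonation. On convergence it is stronger than the chosen route.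
- Against: the tether carbon is not part of the target. After the coupling, the lactone must be opened with a nucleophile that also threatens the pyranone at C2, the C3 acid decarboxylated, and O2' methylated. Ring A in A5 carries 5-OMe, so the late chelation-controlled demethylation returns. A4 needs two multi-step halves.
- Comparison: the chosen route makes the corresponding connection (C2–C3) in one Claisen-type acylation with no atoms to remove, and needs two steps after the key step instead of at least four.

Alternative 3: Ring A is grown on a preformed pyranone. 2-[3-(Benzyloxy)-2,4,5-trimethoxyphenyl]-6-(tributylstannyl)-4H-pyran-4-one (A6) and A1 are coupled at C8–C8a. The resulting cyclobutenone opens and recloses at C5–C4a to give 3'-O-benzylpsiadiarabicin (A7), which is identical with 15.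
- For: this is the strongest alternative. The ring A pattern, including the free 5-OH, is dictated by the components; no selective methylation and no oxidation is needed; A7 is one step from the target, against two steps after the key step in the chosen route.
- Against: A6 is hard to reach. The 2-aryl-4-pyranone must be built and then stannylated at C6, where metalation competes with nucleophilic addition and ring opening. A1 again needs several steps, and tin is used stoichiometrically.
- Comparison: the chosen strategy buys ring A with all three oxygens in place, reaches the key precursor in one step from 9, is tin-free, and confines the risk to one step with a conventional fallback from the shared intermediate 8.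

Key step: step 8

Assumption: compound 9 (2,3-dihydroxy-4-methoxyacetophenone) is bought as its hydrate and dried azeotropically with toluene before step 7, since water would consume the amide base.

## Route

Step 1
Reactants: 1 2,6-dimethoxyphenol
Product: 2 2-(benzyloxy)-1,3-dimethoxybenzene
Conditions: BnBr, K2CO3, acetone, reflux
Reagents that add atoms: benzyl bromide, BrCc1ccccc1
Why: Williamson ether synthesis on the only hydroxyl; the benzyl ether masks the future 3'-OH and later survives acid chloride formation, amide base, the anode potential and methylation.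

Step 2
Reactants: 2 2-(benzyloxy)-1,3-dimethoxybenzene
Product: 4 3-(benzyloxy)-2,4-dimethoxybenzaldehyde, via aryl iminium salt 3 (not isolated)
Conditions: POCl3, DMF, 0 to 80 °C; then ice-water
Reagents that add atoms: N,N-dimethylformamide, CN(C)C=O; water, O
Why: Vilsmeier–Haack formylation; the two positions ortho to one methoxyl and para to the other are equivalent by symmetry and far more activated than the position para to the twisted central benzyloxy group, so one aldehyde should result after hydrolysis of 3.

Step 3
Reactants: 4 3-(benzyloxy)-2,4-dimethoxybenzaldehyde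
Product: 5 3-(benzyloxy)-5-bromo-2,4-dimethoxybenzaldehyde
Conditions: NBS, DMF, rt
Reagents that add atoms: N-bromosuccinimide, O=C1CCC(=O)N1Br
Why: Electrophilic aromatic bromination; C5 is para to the 2-methoxyl and ortho to the 4-methoxyl, whereas C6 is ortho to the deactivating formyl group, and the benzyl ring is not activated enough to compete.

Step 4
Reactants: 5 3-(benzyloxy)-5-bromo-2,4-dimethoxybenzaldehyde
Product: 6 3-(benzyloxy)-5-bromo-2,4-dimethoxybenzoic acid
Conditions: NaClO2, NaH2PO4, 2-methyl-2-butene, t-BuOH–H2O, rt
Reagents that add atoms: sodium chlorite, [Na+].[O-]Cl=O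
Why: Pinnick oxidation of a non-enolisable aldehyde; the alkene traps hypochlorous acid, and with C5 already brominated the ring offers only the poorly activated C6 to stray chlorination.

Step 5
Reactants: 6 3-(benzyloxy)-5-bromo-2,4-dimethoxybenzoic acid
Product: 7 3-(benzyloxy)-2,4,5-trimethoxybenzoic acid
Conditions: NaOMe (excess), CuBr (20 mol %), DMF–MeOH, 110 °C; then aq. HCl
Reagents that add atoms: sodium methoxide, [Na+].[O-]C
Why: Ullmann-type copper-catalysed methoxylation of an aryl bromide; the substrate reacts as its sodium carboxylate, which is inert to methoxide, and the benzyl and methyl ethers are stable to these conditions.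

Step 6
Reactants: 7 3-(benzyloxy)-2,4,5-trimethoxybenzoic acid
Product: 8 3-(benzyloxy)-2,4,5-trimethoxybenzoyl chloride
Conditions: (COCl)2, DMF (cat.), CH2Cl2, 0 °C to rt; evaporate, use crude
Reagents that add atoms: oxalyl chloride, O=C(Cl)C(=O)Cl
Why: Acid chloride formation through the catalytic chloroiminium species; the mild, non-Lewis-acidic conditions leave the benzyl ether intact.

Step 7
Reactants: 8 3-(benzyloxy)-2,4,5-trimethoxybenzoyl chloride; 9 2,3-dihydroxy-4-methoxyacetophenone
Product: 11 1-[3-(benzyloxy)-2,4,5-trimethoxyphenyl]-3-(2,3-dihydroxy-4-methoxyphenyl)propane-1,3-dione, via trilithium enolate bisphenolate 10 (not isolated)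
Conditions: 9, LiN(SiMe3)2 (4.5 equiv), THF, −78 to −10 °C; then 8, −78 °C to rt; cold aq. NH4Cl (pH about 6), Ar
Reagents that add atoms: none
Why: Claisen-type C-acylation of a lithium polyanion of a hydroxyacetophenone; the ketone enolate carbon of 10 is the most nucleophilic site, the fourth equivalent of base absorbs the acidic diketone proton of the product, and the near-neutral quench avoids cyclodehydration through the ortho hydroxyl.

Step 8
Reactants: 11 1-[3-(benzyloxy)-2,4,5-trimethoxyphenyl]-3-(2,3-dihydroxy-4-methoxyphenyl)propane-1,3-dione
Product: 14 2-[3-(benzyloxy)-2,4,5-trimethoxyphenyl]-5,6-dihydroxy-7-methoxy-4H-chromen-4-one (3'-O-benzyl-6-O-demethylpsiadiarabicin), via ring A ortho-quinone 12 (not isolated), via 8a-H dienone adduct 13 (not isolated)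
Conditions: graphite anode, Pt cathode, divided cell, constant potential at the foot of the first anodic wave of 11 (read from a voltammogram, vs Ag/AgCl), MeCN–aq. NaH2PO4/Na2HPO4 buffer pH 7 (1:1), dilute, N2, rt, about 2 F/mol; then aq. Na2S2O4 wash
Reagents that add atoms: none
Why: Proposed new method: two-electron, two-proton oxidation of the catechol of 11 at the anode should give ortho-quinone 12, in which C8a is the β-carbon of both the C5 and the C4 carbonyl groups; the enol or enolate oxygen on C2 adds there, and loss of the C8a proton from dienone 13 restores the benzene ring as catechol 14; the closest known reaction type is the anodic oxidation of catechols in the presence of 1,3-dicarbonyl compounds, where the electrogenerated ortho-quinone is trapped by Michael addition, here redirected to an intramolecular addition through oxygen. The pyranone ring closes in a 6-endo-trig oxa-Michael mode, O1 adding to C8a of the C4a=C8a bond. No stereocentre remains: the sp3 centre at C8a of 13 forms as a racemate and is erased by tautomerisation. The step needs chemoselective oxidation, which the substrate secures because a free catechol is oxidised far below the fully etherified ring B and the benzyl ether. It needs a single site of attack, which the tether and the electronics secure: the enol oxygen can reach only C8a, attack through C3 would make a four-membered ring, and C8 is deactivated by the donor methoxyl on C7. Neutral buffer keeps 11 from cyclodehydrating through the C5 hydroxyl to the isomeric 8-hydroxyflavone and supplies enough enolate for the addition. Because 14 carries one more oxygen donor than 11 and may be oxidised in its turn, the charge is held near two electrons per molecule and the dithionite wash would return any quinone of 14 to 14.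

Step 9
Reactants: 14 2-[3-(benzyloxy)-2,4,5-trimethoxyphenyl]-5,6-dihydroxy-7-methoxy-4H-chromen-4-one
Product: 15 2-[3-(benzyloxy)-2,4,5-trimethoxyphenyl]-5-hydroxy-6,7-dimethoxy-4H-chromen-4-one (3'-O-benzylpsiadiarabicin)
Conditions: MeI (1.1 equiv), K2CO3 (1.1 equiv), degassed DMF, 0 °C to rt, Ar
Reagents that add atoms: iodomethane, CI
Why: Williamson O-methylation; the 5-OH is chelated to the C4 carbonyl and is both less acidic and less nucleophilic than the 6-OH, so one equivalent of base and electrophile should methylate O6 only.

Step 10
Reactants: 15 2-[3-(benzyloxy)-2,4,5-trimethoxyphenyl]-5-hydroxy-6,7-dimethoxy-4H-chromen-4-one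
Product: 16 5-hydroxy-2-(3-hydroxy-2,4,5-trimethoxyphenyl)-6,7-dimethoxy-4H-chromen-4-one (psiadiarabicin)
Conditions: H2 (1 atm), Pd/C, EtOAc–MeOH, rt
Reagents that add atoms: none
Why: Catalytic hydrogenolysis of the benzyl aryl ether; at one atmosphere and room temperature the flavone C2=C3 bond and the methyl ethers should be untouched.

## Compound list

1 | 2,6-dimethoxyphenol | COc1cccc(OC)c1O | starting material
2 | 2-(benzyloxy)-1,3-dimethoxybenzene | COc1cccc(OC)c1OCc1ccccc1 | intermediate
3 | N-{[3-(benzyloxy)-2,4-dimethoxyphenyl]methylidene}-N-methylmethanaminium dichlorophosphate (not isolated) | C[N+](C)=Cc1ccc(OC)c(OCc2ccccc2)c1OC.[O-]P(=O)(Cl)Cl | intermediate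
4 | 3-(benzyloxy)-2,4-dimethoxybenzaldehyde | COc1ccc(C=O)c(OC)c1OCc1ccccc1 | intermediate
5 | 3-(benzyloxy)-5-bromo-2,4-dimethoxybenzaldehyde | COc1c(Br)cc(C=O)c(OC)c1OCc1ccccc1 | intermediate
6 | 3-(benzyloxy)-5-bromo-2,4-dimethoxybenzoic acid | COc1c(Br)cc(C(=O)O)c(OC)c1OCc1ccccc1 | intermediate
7 | 3-(benzyloxy)-2,4,5-trimethoxybenzoic acid | COc1cc(C(=O)O)c(OC)c(OCc2ccccc2)c1OC | intermediate
8 | 3-(benzyloxy)-2,4,5-trimethoxybenzoyl chloride | COc1cc(C(=O)Cl)c(OC)c(OCc2ccccc2)c1OC | intermediate
9 | 2,3-dihydroxy-4-methoxyacetophenone | CC(=O)c1ccc(OC)c(O)c1O | starting material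
10 | trilithium 3-(1-oxidoethenyl)-6-methoxybenzene-1,2-diolate (not isolated) | [Li+].[Li+].[Li+].C=C([O-])c1ccc(OC)c([O-])c1[O-] | intermediate
11 | 1-[3-(benzyloxy)-2,4,5-trimethoxyphenyl]-3-(2,3-dihydroxy-4-methoxyphenyl)propane-1,3-dione | COc1ccc(C(=O)CC(=O)c2cc(OC)c(OC)c(OCc3ccccc3)c2OC)c(O)c1O | intermediate
12 | 1-[3-(benzyloxy)-2,4,5-trimethoxyphenyl]-3-(4-methoxy-5,6-dioxocyclohexa-1,3-dien-1-yl)propane-1,3-dione (not isolated) | COC1=CC=C(C(=O)CC(=O)c2cc(OC)c(OC)c(OCc3ccccc3)c2OC)C(=O)C1=O | intermediate
13 | 2-[3-(benzyloxy)-2,4,5-trimethoxyphenyl]-5-hydroxy-7-methoxy-8aH-chromene-4,6-dione, racemic at C8a (not isolated) | COC1=CC2OC(c3cc(OC)c(OC)c(OCc4ccccc4)c3OC)=CC(=O)C2=C(O)C1=O | intermediate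
14 | 2-[3-(benzyloxy)-2,4,5-trimethoxyphenyl]-5,6-dihydroxy-7-methoxy-4H-chromen-4-one | COc1cc(-c2cc(=O)c3c(O)c(O)c(OC)cc3o2)c(OC)c(OCc2ccccc2)c1OC | intermediate
15 | 2-[3-(benzyloxy)-2,4,5-trimethoxyphenyl]-5-hydroxy-6,7-dimethoxy-4H-chromen-4-one | COc1cc(-c2cc(=O)c3c(O)c(OC)c(OC)cc3o2)c(OC)c(OCc2ccccc2)c1OC | intermediate
16 | psiadiarabicin, 5-hydroxy-2-(3-hydroxy-2,4,5-trimethoxyphenyl)-6,7-dimethoxy-4H-chromen-4-one | COc1cc(-c2cc(=O)c3c(O)c(OC)c(OC)cc3o2)c(OC)c(O)c1OC | target

## Step count and least certain steps

Total step count: 10. Longest linear sequence: 10 steps (1 to 16 through steps 1 to 10; 9 enters at step 7).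

Step 8 (key step). Several processes could go wrong.
- The cyclised catechol may be oxidised further, and its quinone may then lose the 7-methoxyl or take up water at C8.
- Water, or the enol carbon of a second molecule, may trap 12 before the ring closes, giving hydroxylation or dimerisation.
- The ring closure may be slow, because the chelated enol must rotate about C3–C4 before its oxygen can reach C8a.
- Polymeric films may passivate the anode.

The fallback uses known chemistry, sets out from acid chloride 8 and comes back at target 16. Acid chloride 8 is joined to commercial 1-(6-hydroxy-2,3,4-trimethoxyphenyl)ethanone F1 by the same lithium polyanion C-acylation (LiN(SiMe3)2, THF), which should give 1-[3-(benzyloxy)-2,4,5-trimethoxyphenyl]-3-(6-hydroxy-2,3,4-trimethoxyphenyl)propane-1,3-dione F2. Catalytic H2SO4 in AcOH closes the pyranone by cyclodehydration through the only ortho hydroxyl and should give 2-[3-(benzyloxy)-2,4,5-trimethoxyphenyl]-5,6,7-trimethoxy-4H-chromen-4-one F3. BCl3 with pentamethylbenzene in CH2Cl2 (−78 to 0 °C) then removes the benzyl group and the carbonyl-chelated 5-O-methyl group in one operation and delivers 16. The price is the late Lewis-acid dealkylation that the main route avoids, with some risk to the 6-methoxyl and to the methoxyls next to the freed 3'-oxygen.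

Step 7. O-acylation of the two phenoxide oxygens may compete with C-acylation of the enolate, the trilithium salt 10 may be poorly soluble, and the catecholate may be oxidised by adventitious air. The fallback sets out from 9 (with 8) and comes back at 11 by a Baker–Venkataraman sequence. Both hydroxyls of 9 are acylated with two equivalents of 8 (Et3N, DMAP, CH2Cl2) to give 3-acetyl-6-methoxy-1,2-phenylene bis[3-(benzyloxy)-2,4,5-trimethoxybenzoate] F4. KOt-Bu in THF moves the ortho ester group onto the enolate carbon to give 2-hydroxy-6-methoxy-3-{3-[3-(benzyloxy)-2,4,5-trimethoxyphenyl]-3-oxopropanoyl}phenyl 3-(benzyloxy)-2,4,5-trimethoxybenzoate F5. K2CO3 in MeOH at room temperature cleaves the remaining aryl ester and gives 11.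

Step 5. The electron-rich, hindered aryl bromide may exchange slowly, and reductive loss of bromine by hydride transfer from methoxide may compete. The fallback sets out from 6 and comes back at 7, introducing the oxygen as hydroxide at palladium and the methyl group afterwards. Pd2(dba)3 with tBuXPhos and KOH in dioxane–H2O at 100 °C should give 3-(benzyloxy)-5-hydroxy-2,4-dimethoxybenzoic acid F6. MeI and K2CO3 in DMF methylate phenol and acid to methyl 3-(benzyloxy)-2,4,5-trimethoxybenzoate F7, and LiOH in THF–H2O gives 7.

Step 9. Methylation may continue to the chelated 5-OH, and the catecholate may be oxidised by air before it is alkylated. The fallback sets out from 14 and comes back at 16, giving up the selectivity. Excess MeI and K2CO3 in DMF at 60 °C methylate both hydroxyls to 2-[3-(benzyloxy)-2,4,5-trimethoxyphenyl]-5,6,7-trimethoxy-4H-chromen-4-one F8 (the same flavone as F3). BCl3 with pentamethylbenzene in CH2Cl2 then cleaves the chelated 5-O-methyl group and the benzyl ether to give 16, bypassing 15 and step 10.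

## Further compounds

F1 | step 8 | 1-(6-hydroxy-2,3,4-trimethoxyphenyl)ethanone (commercial) | CC(=O)c1c(O)cc(OC)c(OC)c1OC
F2 | step 8 | 1-[3-(benzyloxy)-2,4,5-trimethoxyphenyl]-3-(6-hydroxy-2,3,4-trimethoxyphenyl)propane-1,3-dione | COc1cc(O)c(C(=O)CC(=O)c2cc(OC)c(OC)c(OCc3ccccc3)c2OC)c(OC)c1OC
F3 | step 8 | 2-[3-(benzyloxy)-2,4,5-trimethoxyphenyl]-5,6,7-trimethoxy-4H-chromen-4-one | COc1cc(-c2cc(=O)c3c(OC)c(OC)c(OC)cc3o2)c(OC)c(OCc2ccccc2)c1OC
F4 | step 7 | 3-acetyl-6-methoxy-1,2-phenylene bis[3-(benzyloxy)-2,4,5-trimethoxybenzoate] | CC(=O)c1ccc(OC)c(OC(=O)c2cc(OC)c(OC)c(OCc3ccccc3)c2OC)c1OC(=O)c1cc(OC)c(OC)c(OCc2ccccc2)c1OC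
F5 | step 7 | 2-hydroxy-6-methoxy-3-{3-[3-(benzyloxy)-2,4,5-trimethoxyphenyl]-3-oxopropanoyl}phenyl 3-(benzyloxy)-2,4,5-trimethoxybenzoate | COc1ccc(C(=O)CC(=O)c2cc(OC)c(OC)c(OCc3ccccc3)c2OC)c(O)c1OC(=O)c1cc(OC)c(OC)c(OCc2ccccc2)c1OC
F6 | step 5 | 3-(benzyloxy)-5-hydroxy-2,4-dimethoxybenzoic acid | COc1c(O)cc(C(=O)O)c(OC)c1OCc1ccccc1
F7 | step 5 | methyl 3-(benzyloxy)-2,4,5-trimethoxybenzoate | COC(=O)c1cc(OC)c(OC)c(OCc2ccccc2)c1OC
F8 | step 9 | 2-[3-(benzyloxy)-2,4,5-trimethoxyphenyl]-5,6,7-trimethoxy-4H-chromen-4-one | COc1cc(-c2cc(=O)c3c(OC)c(OC)c(OC)cc3o2)c(OC)c(OCc2ccccc2)c1OC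
A1 | alternative 1 | 4-chloro-2,3-dimethoxycyclobut-2-en-1-one (racemic) | COC1=C(OC)C(Cl)C1=O
A2 | alternative 1 | methyl (Z)-3-methoxy-2-(tributylstannyl)prop-2-enoate | CO/C=C(\[Sn](CCCC)(CCCC)CCCC)C(=O)OC
A3 | alternative 1 | methyl 3-hydroxy-2,4,5-trimethoxybenzoate | COC(=O)c1cc(OC)c(OC)c(O)c1OC
A4 | alternative 2 | 2-(benzyloxy)-6-bromo-3,4-dimethoxyphenyl 5,6,7-trimethoxy-4-oxo-4H-chromene-3-carboxylate | COc1cc2occ(C(=O)Oc3c(Br)cc(OC)c(OC)c3OCc3ccccc3)c(=O)c2c(OC)c1OC
A5 | alternative 2 | lactone-bridged 2-arylchromone (C3 carboxylate tied to O2') | O=C1Oc2c(OCc3ccccc3)c(OC)c(OC)cc2-c2oc3cc(OC)c(OC)c(OC)c3c(=O)c21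
A6 | alternative 3 | 2-[3-(benzyloxy)-2,4,5-trimethoxyphenyl]-6-(tributylstannyl)-4H-pyran-4-one | COc1cc(-c2cc(=O)cc([Sn](CCCC)(CCCC)CCCC)o2)c(OC)c(OCc2ccccc2)c1OC
A7 | alternative 3 | 3'-O-benzylpsiadiarabicin (identical with 15) | COc1cc(-c2cc(=O)c3c(O)c(OC)c(OC)cc3o2)c(OC)c(OCc2ccccc2)c1OC
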